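**Retrosynthetic overview**

1. Numbering (verticillane): C1 bridgehead CH; C2, C3 CH2; C4(=C20H2); C5 CH2; C6 CH-OAc; C7=C8(CH3); C9 CH2; C10 lactone CH-O; C11=C12 ring-fusion alkene; C13, C14 ring CH2; C15 CMe2; C18 lactone C=O.
2. Endgame: 26 comes from the C2 ketone 23 (Luche reduction, Barton–McCombie deoxygenation). This ketone is the temporary activating group of the key step.
3. Key disconnection: a retro type 2 intramolecular Diels–Alder reaction of 23 cuts C1–C15 and C13–C14 together. It opens the cyclohexene and the twelve-membered ring (both carbocycles of the bicyclo[9.3.1] core) and leaves the monocyclic lactone 22, whose linear chain ends in a vinyl ketone.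
4. Enabling feature: the tetrasubstituted C11=C12 alkene shared by the butenolide and the cyclohexene, flanked by C15Me2 and C13H2, is a Diels–Alder retron. In 22 it is an α-methylidene-β-isopropylidene lactone: the five-membered ring locks the diene s-cis, and the C10 stereocentre carries the tether and so fixes the diene face.
5. 22 comes from Stille coupling/lactonisation (C11–C12), Keck allylation (C5–C6, sets C6), vinylogous Mukaiyama aldol (C9–C10, sets C10) and Hosomi–Sakurai allylation (C2–C3). Ring order: lactone (step 14), then cyclohexene and macrocycle together (step 16).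

Key step: step 16

Assumption 1: in step 3 the antipode of the chiral bisphosphoramide is the one that opens the Re face of aldehyde 2. The sense is to be checked on 6 (MTPA esters), and the mirror-image catalyst is used if needed.

Assumption 2: the C2 carbinol carbon (12–17, 20, 21, 24, 25) is carried as a mixture of epimers and written without a descriptor. It is planar in 22 and 23 and is a CH2 in 26.

**Step 1**
Reactants: 1 2-methylbut-3-yn-2-ol
Product: 2 2-iodo-3-methylbut-2-enal
Conditions: NIS (1.1 equiv), Ph3PAuNTf2 (2 mol %), MoO2(acac)2 (2 mol %), Ph3PO (10 mol %), CH2Cl2, rt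
Reagents that add atoms: N-iodosuccinimide O=C1CCC(=O)N1I
Why: Halogenative Meyer–Schuster rearrangement, in which 1,3-transposition of the tertiary propargylic alcohol gives a metal allenolate that NIS iodinates at the central carbon; both β-substituents are methyl, so no alkene geometry is at stake.

**Step 2**
Reactants: 3 ethyl 3-methylbut-2-enoate
Product: 5 tert-butyl[(1-ethoxy-3-methylbuta-1,3-dien-1-yl)oxy]dimethylsilane, via lithium dienolate 4 (not isolated)
Conditions: LDA, THF/DMPU, −78 °C; then TBSCl, −78 °C to rt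
Reagents that add atoms: tert-butyldimethylsilyl chloride CC(C)(C)[Si](C)(C)Cl
Why: Kinetic γ-deprotonation of the senecioate and O-silylation of the extended enolate (silyl ketene acetal formation) should give the dienolate equivalent for the vinylogous aldol.

**Step 3**
Reactants: 2 2-iodo-3-methylbut-2-enal; 5 tert-butyl[(1-ethoxy-3-methylbuta-1,3-dien-1-yl)oxy]dimethylsilane
Product: 6 ethyl (2E,5R)-5-hydroxy-6-iodo-3,7-dimethylocta-2,6-dienoate
Conditions: SiCl4 (1.1 equiv), chiral binaphthyldiamine-derived bisphosphoramide (5 mol %), i-Pr2NEt (10 mol %), CH2Cl2, −78 °C; aq NaHCO3 work-up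
Reagents that add atoms: none
Why: Catalytic enantioselective vinylogous Mukaiyama aldol reaction (Lewis-base-activated SiCl4), in which the chiral silicon cation binds the conjugated aldehyde, the dienolate attacks with its γ-carbon on the Re face to set (R)-C10, and the open transition state from the s-trans dienolate should give the (E)-enoate.

**Step 4**
Reactants: 6 ethyl (2E,5R)-5-hydroxy-6-iodo-3,7-dimethylocta-2,6-dienoate
Product: 7 ethyl (2E,5R)-6-iodo-3,7-dimethyl-5-(triethylsilyloxy)octa-2,6-dienoate
Conditions: TESCl, imidazole, CH2Cl2, 0 °C to rt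
Reagents that add atoms: chlorotriethylsilane CC[Si](Cl)(CC)CC
Why: Standard silylation masks the C10 alcohol for the reduction and allylation steps and is removable later beside an acetate.

**Step 5**
Reactants: 7 ethyl (2E,5R)-6-iodo-3,7-dimethyl-5-(triethylsilyloxy)octa-2,6-dienoate
Product: 8 (2E,5R)-6-iodo-3,7-dimethyl-5-(triethylsilyloxy)octa-2,6-dien-1-ol
Conditions: DIBAL-H (2.2 equiv), CH2Cl2, −78 °C; Rochelle salt
Reagents that add atoms: none
Why: 1,2-Reduction of an enoate with DIBAL-H leaves the vinyl iodide, the silyl ether and the alkene geometry untouched.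

**Step 6**
Reactants: 8 (2E,5R)-6-iodo-3,7-dimethyl-5-(triethylsilyloxy)octa-2,6-dien-1-ol
Product: 9 (2E,5R)-6-iodo-3,7-dimethyl-5-(triethylsilyloxy)octa-2,6-dienal
Conditions: activated MnO2, CH2Cl2, rt
Reagents that add atoms: none
Why: Allylic oxidation with MnO2 stops at the enal and does not isomerise the trisubstituted alkene.

**Step 7**
Reactants: 10 [2-(chloromethyl)prop-2-en-1-yl]trimethylsilane; 11 acrolein
Product: 12 5-(chloromethyl)hexa-1,5-dien-3-ol (racemic)
Conditions: TiCl4 (1.0 equiv), CH2Cl2, −78 °C
Reagents that add atoms: none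
Why: Hosomi–Sakurai allylation, in which enals react 1,2 at the aldehyde and the SE2' attack regenerates the 1,1-disubstituted alkene; the carbinol is deliberately racemic because it is oxidised in step 15.

**Step 8**
Reactants: 12 5-(chloromethyl)hexa-1,5-dien-3-ol
Product: 13 {[5-(chloromethyl)hexa-1,5-dien-3-yl]oxy}triethylsilane
Conditions: TESCl, imidazole, CH2Cl2, 0 °C
Reagents that add atoms: chlorotriethylsilane CC[Si](Cl)(CC)CC
Why: Silylation under weakly basic conditions blocks the alcohol before it can close onto the allylic chloride to give a methylidenetetrahydrofuran.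

**Step 9**
Reactants: 13 {[5-(chloromethyl)hexa-1,5-dien-3-yl]oxy}triethylsilane
Product: 14 tributyl[2-methylidene-4-(triethylsilyloxy)hex-5-en-1-yl]stannane
Conditions: Bu3SnH, LDA, THF, 0 °C; then 13, −78 to 0 °C
Reagents that add atoms: tributyltin hydride CCCC[SnH](CCCC)CCCC
Why: Displacement of the allylic chloride by tributylstannyllithium gives the same product by SN2 or SN2' attack.

**Step 10**
Reactants: 9 (2E,5R)-6-iodo-3,7-dimethyl-5-(triethylsilyloxy)octa-2,6-dienal; 14 tributyl[2-methylidene-4-(triethylsilyloxy)hex-5-en-1-yl]stannane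
Product: 15 (7S,8E,11R)-12-iodo-9,13-dimethyl-5-methylidene-3,11-bis(triethylsilyloxy)tetradeca-1,8,12-trien-7-ol
Conditions: (S)-BINOL (10 mol %), Ti(Oi-Pr)4 (10 mol %), 4 Å MS, CH2Cl2, −20 °C
Reagents that add atoms: none
Why: Keck catalytic asymmetric allylation, in which the (S)-BINOL–titanium Lewis acid directs the 2-substituted allylstannane to the Si face of the enal and sets (S)-C6, while the SE2' course places the alkene as the exocyclic C4=C20 methylidene.

**Step 11**
Reactants: 15 (7S,8E,11R)-12-iodo-9,13-dimethyl-5-methylidene-3,11-bis(triethylsilyloxy)tetradeca-1,8,12-trien-7-ol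
Product: 16 (7S,8E,11R)-12-iodo-9,13-dimethyl-5-methylidene-3,11-bis(triethylsilyloxy)tetradeca-1,8,12-trien-7-yl acetate
Conditions: Ac2O, DMAP (cat.), pyridine, 0 °C to rt
Reagents that add atoms: acetic anhydride CC(=O)OC(C)=O
Why: Acylation of the only free alcohol installs the acetate of the target with retention at C6.

**Step 12**
Reactants: 16 (7S,8E,11R)-12-iodo-9,13-dimethyl-5-methylidene-3,11-bis(triethylsilyloxy)tetradeca-1,8,12-trien-7-yl acetate
Product: 17 (7S,8E,11R)-3,11-dihydroxy-12-iodo-9,13-dimethyl-5-methylidenetetradeca-1,8,12-trien-7-yl acetate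
Conditions: HF·pyridine, pyridine, THF, 0 °C
Reagents that add atoms: none
Why: Buffered fluoride cleaves both triethylsilyl ethers in one operation, and the acetate cannot migrate because both new alcohols are remote from it.

**Step 13**
Reactants: 18 methyl propiolate
Product: 19 methyl 2-(tributylstannyl)prop-2-enoate
Conditions: Bu3SnH, Pd(PPh3)4 (2 mol %), THF, 0 °C to rt
Reagents that add atoms: tributyltin hydride CCCC[SnH](CCCC)CCCC
Why: Palladium-catalysed syn-hydrostannation of an alkynoate places tin mainly on the carbon α to the ester.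

**Step 14**
Reactants: 17 (7S,8E,11R)-3,11-dihydroxy-12-iodo-9,13-dimethyl-5-methylidenetetradeca-1,8,12-trien-7-yl acetate; 19 methyl 2-(tributylstannyl)prop-2-enoate
Product: 21 (2E,4S)-8-hydroxy-2-methyl-6-methylidene-1-[(2R)-4-methylidene-5-oxo-3-(propan-2-ylidene)oxolan-2-yl]deca-2,9-dien-4-yl acetate, via hydroxy diene ester 20 (not isolated)
Conditions: Pd(PPh3)4 (10 mol %), CuI (20 mol %), CsF (2 equiv), BHT, DMF, rt to 40 °C; then PPTS (cat.), CH2Cl2, rt
Reagents that add atoms: none
Why: Copper- and fluoride-assisted Stille coupling joins C11 to C12 at the vinyl iodide faster than Pd(0) ionises the hindered allylic acetate, and the C10 hydroxyl of 20 then closes the γ-lactone (5-exo-trig acyl substitution) without touching C10.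

**Step 15**
Reactants: 21 (2E,4S)-8-hydroxy-2-methyl-6-methylidene-1-[(2R)-4-methylidene-5-oxo-3-(propan-2-ylidene)oxolan-2-yl]deca-2,9-dien-4-yl acetate
Product: 22 (2E,4S)-2-methyl-6-methylidene-1-[(2R)-4-methylidene-5-oxo-3-(propan-2-ylidene)oxolan-2-yl]-8-oxodeca-2,9-dien-4-yl acetate
Conditions: Dess–Martin periodinane, NaHCO3, CH2Cl2, 0 °C; short neutral silica plug, used at once
Reagents that add atoms: none
Why: Buffered Dess–Martin oxidation of the only free (allylic) alcohol unmasks the vinyl ketone dienophile, merges the C2 epimers and is neutral enough not to move the β,γ-alkene C4=C20 into conjugation.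

**Step 16**
Reactants: 22 (2E,4S)-2-methyl-6-methylidene-1-[(2R)-4-methylidene-5-oxo-3-(propan-2-ylidene)oxolan-2-yl]-8-oxodeca-2,9-dien-4-yl acetate
Product: 23 (1R,6S,7E,10R)-6-acetoxy-2-oxoverticilla-4(20),7,11-trien-18,10-olide
Conditions: slow addition into toluene (final 0.5 mM), BHT (cat.), base-washed glassware, 110–120 °C
Reagents that add atoms: none
Why: Heating the dilute enone should trigger a concerted, asynchronous type 2 intramolecular Diels–Alder reaction in which the bis-exocyclic diene C13=C12–C11=C15 adds suprafacially to the vinyl ketone C14=C1, the unhindered C13–C14 bond leading and the C1–C15 bond (tertiary CH to quaternary CMe2) closing late. The closest known reaction types are type 2 IMDA reactions that give bicyclo[n.3.1] bridgehead alkenes, macrocycle-forming IMDA reactions run at high dilution, and intermolecular additions of acrylic dienophiles to 1,1-dimethyl-2,3-disubstituted butadienes, which bond the gem-dimethyl terminus to the acceptor-bearing carbon. The cyclohexene closes as the [4π+2π] ring and the twelve-membered carbocycle closes with it in the 1,3-bridging (meta) mode, because the nine-carbon tether C2–C10 joins dienophile carbon C1 to diene carbon C11, which leaves C11=C12 as the bridgehead alkene of the new butenolide. The one new stereocentre, C1, is controlled by C10: the C9 arm stands on one face of the flat diene lactone and delivers the dienophile to that face, with the C2 carbonyl (the first tether atom) endo as both the Alder rule and the shortest span demand, so that C2 and C9 end on the same face, i.e. (1R) from (10R). Regioselectivity rests on the ortho effect of the two C15 methyl groups and the para effect of the C12 carboxyl group, chemoselectivity on the vinyl ketone being the only activated 2π unit in the chain (C4=C20 and C7=C8 are unactivated), and the absence of a Lewis acid keeps C4=C20 from attacking the enone. High dilution and BHT should hold back dimerisation through the α-methylidene lactone, and the splayed exocyclic bonds of the five-membered ring should slow the [1,5]-H shift of the diene at this temperature.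

**Step 17**
Reactants: 23 (1R,6S,7E,10R)-6-acetoxy-2-oxoverticilla-4(20),7,11-trien-18,10-olide
Product: 24 (1R,6S,7E,10R)-6-acetoxy-2-hydroxyverticilla-4(20),7,11-trien-18,10-olide
Conditions: NaBH4, CeCl3·7H2O, MeOH, −78 to −40 °C
Reagents that add atoms: none
Why: Luche reduction takes the saturated ketone faster than the tetrasubstituted butenolide or the acetate and is too weakly basic to epimerise C1 or C10; the configuration of the new carbinol is irrelevant because the oxygen is removed.

**Step 18**
Reactants: 24 (1R,6S,7E,10R)-6-acetoxy-2-hydroxyverticilla-4(20),7,11-trien-18,10-olide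
Product: 25 (1R,6S,7E,10R)-6-acetoxy-2-[(1H-imidazol-1-ylcarbonothioyl)oxy]verticilla-4(20),7,11-trien-18,10-olide
Conditions: 1,1'-thiocarbonyldiimidazole, DMAP (cat.), 1,2-dichloroethane, 70 °C
Reagents that add atoms: 1,1'-thiocarbonyldiimidazole S=C(n1ccnc1)n1ccnc1
Why: Thioacylation under near-neutral conditions (first half of the Barton–McCombie sequence) spares the acetate and the acidic C10–H of the butenolide.

**Step 19**
Reactants: 25 (1R,6S,7E,10R)-6-acetoxy-2-[(1H-imidazol-1-ylcarbonothioyl)oxy]verticilla-4(20),7,11-trien-18,10-olide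
Product: 26 (1R,6S,7E,10R)-6-acetoxyverticilla-4(20),7,11-trien-18,10-olide (target)
Conditions: Bu3SnH (0.2 M), AIBN (cat.), toluene, 90 °C
Reagents that add atoms: none
Why: Barton–McCombie deoxygenation, in which the secondary C2 radical released by β-scission should be trapped by concentrated stannane faster than it can add across the ring to C7=C8, and no stereocentre is touched.

**Compound list**

1 | 2-methylbut-3-yn-2-ol | CC(C)(O)C#C | starting material
2 | 2-iodo-3-methylbut-2-enal | CC(C)=C(I)C=O | intermediate
3 | ethyl 3-methylbut-2-enoate | CCOC(=O)C=C(C)C | starting material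
4 | lithium 1-ethoxy-3-methylbuta-1,3-dien-1-olate (not isolated) | C=C(C)C=C(OCC)O[Li] | intermediate
5 | tert-butyl[(1-ethoxy-3-methylbuta-1,3-dien-1-yl)oxy]dimethylsilane | C=C(C)C=C(OCC)O[Si](C)(C)C(C)(C)C | intermediate
6 | ethyl (2E,5R)-5-hydroxy-6-iodo-3,7-dimethylocta-2,6-dienoate | CCOC(=O)/C=C(C)/C[C@@H](O)C(I)=C(C)C | intermediate
7 | ethyl (2E,5R)-6-iodo-3,7-dimethyl-5-(triethylsilyloxy)octa-2,6-dienoate | CCOC(=O)/C=C(C)/C[C@@H](O[Si](CC)(CC)CC)C(I)=C(C)C | intermediate
8 | (2E,5R)-6-iodo-3,7-dimethyl-5-(triethylsilyloxy)octa-2,6-dien-1-ol | OC/C=C(C)/C[C@@H](O[Si](CC)(CC)CC)C(I)=C(C)C | intermediate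
9 | (2E,5R)-6-iodo-3,7-dimethyl-5-(triethylsilyloxy)octa-2,6-dienal | O=C/C=C(C)/C[C@@H](O[Si](CC)(CC)CC)C(I)=C(C)C | intermediate
10 | [2-(chloromethyl)prop-2-en-1-yl]trimethylsilane | C=C(CCl)C[Si](C)(C)C | starting material
11 | acrolein | C=CC=O | starting material
12 | 5-(chloromethyl)hexa-1,5-dien-3-ol (racemic) | C=CC(O)CC(=C)CCl | intermediate
13 | {[5-(chloromethyl)hexa-1,5-dien-3-yl]oxy}triethylsilane | C=CC(O[Si](CC)(CC)CC)CC(=C)CCl | intermediate
14 | tributyl[2-methylidene-4-(triethylsilyloxy)hex-5-en-1-yl]stannane | C=CC(O[Si](CC)(CC)CC)CC(=C)C[Sn](CCCC)(CCCC)CCCC | intermediate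
15 | (7S,8E,11R)-12-iodo-9,13-dimethyl-5-methylidene-3,11-bis(triethylsilyloxy)tetradeca-1,8,12-trien-7-ol | C=CC(O[Si](CC)(CC)CC)CC(=C)C[C@H](O)/C=C(C)/C[C@@H](O[Si](CC)(CC)CC)C(I)=C(C)C | intermediate
16 | (7S,8E,11R)-12-iodo-9,13-dimethyl-5-methylidene-3,11-bis(triethylsilyloxy)tetradeca-1,8,12-trien-7-yl acetate | C=CC(O[Si](CC)(CC)CC)CC(=C)C[C@H](OC(C)=O)/C=C(C)/C[C@@H](O[Si](CC)(CC)CC)C(I)=C(C)C | intermediate
17 | (7S,8E,11R)-3,11-dihydroxy-12-iodo-9,13-dimethyl-5-methylidenetetradeca-1,8,12-trien-7-yl acetate | C=CC(O)CC(=C)C[C@H](OC(C)=O)/C=C(C)/C[C@@H](O)C(I)=C(C)C | intermediate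
18 | methyl propiolate | C#CC(=O)OC | starting material
19 | methyl 2-(tributylstannyl)prop-2-enoate | C=C(C(=O)OC)[Sn](CCCC)(CCCC)CCCC | intermediate
20 | methyl 3-[(1R,3E,5S)-5-acetoxy-1,9-dihydroxy-3-methyl-7-methylideneundeca-3,10-dien-1-yl]-4-methyl-2-methylidenepent-3-enoate (not isolated) | C=CC(O)CC(=C)C[C@H](OC(C)=O)/C=C(C)/C[C@@H](O)C(=C(C)C)C(=C)C(=O)OC | intermediate
21 | (2E,4S)-8-hydroxy-2-methyl-6-methylidene-1-[(2R)-4-methylidene-5-oxo-3-(propan-2-ylidene)oxolan-2-yl]deca-2,9-dien-4-yl acetate | C=CC(O)CC(=C)C[C@H](OC(C)=O)/C=C(C)/C[C@H]1OC(=O)C(=C)C1=C(C)C | intermediate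
22 | (2E,4S)-2-methyl-6-methylidene-1-[(2R)-4-methylidene-5-oxo-3-(propan-2-ylidene)oxolan-2-yl]-8-oxodeca-2,9-dien-4-yl acetate | C=CC(=O)CC(=C)C[C@H](OC(C)=O)/C=C(C)/C[C@H]1OC(=O)C(=C)C1=C(C)C | intermediate
23 | (1R,6S,7E,10R)-6-acetoxy-2-oxoverticilla-4(20),7,11-trien-18,10-olide | C=C1CC(=O)[C@@H]2CCC3=C([C@@H](C/C(C)=C/[C@@H](OC(C)=O)C1)OC3=O)C2(C)C | intermediate
24 | (1R,6S,7E,10R)-6-acetoxy-2-hydroxyverticilla-4(20),7,11-trien-18,10-olide | C=C1CC(O)[C@@H]2CCC3=C([C@@H](C/C(C)=C/[C@@H](OC(C)=O)C1)OC3=O)C2(C)C | intermediate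
25 | (1R,6S,7E,10R)-6-acetoxy-2-[(1H-imidazol-1-ylcarbonothioyl)oxy]verticilla-4(20),7,11-trien-18,10-olide | C=C1CC(OC(=S)n4ccnc4)[C@@H]2CCC3=C([C@@H](C/C(C)=C/[C@@H](OC(C)=O)C1)OC3=O)C2(C)C | intermediate
26 | (1R,6S,7E,10R)-6-acetoxyverticilla-4(20),7,11-trien-18,10-olide | C=C1CC[C@@H]2CCC3=C([C@@H](C/C(C)=C/[C@@H](OC(C)=O)C1)OC3=O)C2(C)C | target

Total step count: 19. Longest linear sequence: 14 (steps 1, 3–6, 10–12, 14–19).

**Steps most likely to fail**

(1) Step 16.
- What may go wrong: the effective molarity for a twelve-membered closure may be too low for the hindered C15 terminus. The cycloaddition could then be outrun by dimerisation through the α-methylidene lactone, by a [1,5]-H shift of the diene, or by closure in the 1,4-bridging orientation.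
- Fallback (sets out from 9, 12 and 19, comes back at 23): the two ring closures are separated, so the cycloaddition can be run concentrated.
- HF·pyridine frees (2E,5R)-5-hydroxy-6-iodo-3,7-dimethylocta-2,6-dienal F1.
- Stille coupling of F1 with 19 passes through the hydroxy diene ester F2 and, after lactonisation, gives the diene lactone enal F3.
- Dess–Martin oxidation of 12 gives 5-(chloromethyl)hexa-1,5-dien-3-one F4.
- An intermolecular Diels–Alder reaction of F3 with excess F4 gives the bicyclic butenolide F5. Its C1 epimers can be interconverted with DBU because C1 is α to the ketone, and the (1R) epimer is carried on.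
- An intramolecular Nozaki–Hiyama–Kishi allylation of the allylic chloride onto the enal (CrCl2, chiral oxazoline–sulfonamide ligand, high dilution) closes the macrocycle at C5–C6 to give the macrocyclic keto alcohol F6.
- Acetylation of F6 gives 23.

(2) Step 14.
- What may go wrong: oxidative addition and transmetalation at the tetrasubstituted iodide may be slow. That would allow cine substitution of the α-stannyl acrylate, ionisation of the allylic acetate by Pd(0), or self-cycloaddition of the diene as it forms.
- Fallback (sets out from 17, comes back at 21): the acrylate unit is built from a small alkyne and carbon monoxide.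
- Sonogashira coupling of 17 with trimethylsilylacetylene gives the silyl enyne F7.
- TBAF buffered with AcOH gives the terminal enyne F8.
- Palladium-catalysed cyclocarbonylation of its but-3-yn-1-ol unit (PdCl2, PPh3, SnCl2, CO, MeCN) forms the α-methylidene lactone 21.

(3) Step 3.
- What may go wrong: facial selectivity on the twisted, hindered α-iodo enal may be poor. α-Attack of the dienolate, or erosion of the alkene geometry followed by lactonisation of the Z isomer, may also intervene.
- Fallback (sets out from 2, comes back at 7): C10 and the alkene are set in separate steps.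
- (R)-BINOL/Ti(Oi-Pr)4-catalysed propargylation of 2 with allenyltributylstannane gives (4R)-5-iodo-6-methylhept-5-en-1-yn-4-ol F9.
- TESCl/imidazole gives its triethylsilyl ether F10.
- Zirconium-catalysed methylalumination of the terminal alkyne (Me3Al, Cp2ZrCl2), followed by ethyl chloroformate, gives the geometrically pure (E)-enoate 7.

**Further compounds**

F1 | step 16 | (2E,5R)-5-hydroxy-6-iodo-3,7-dimethylocta-2,6-dienal | O=C/C=C(C)/C[C@@H](O)C(I)=C(C)C
F2 | step 16 | methyl 3-[(1R,3E)-1-hydroxy-3-methyl-5-oxopent-3-en-1-yl]-4-methyl-2-methylidenepent-3-enoate | O=C/C=C(C)/C[C@@H](O)C(=C(C)C)C(=C)C(=O)OC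
F3 | step 16 | (2E)-3-methyl-4-[(2R)-4-methylidene-5-oxo-3-(propan-2-ylidene)oxolan-2-yl]but-2-enal | O=C/C=C(C)/C[C@H]1OC(=O)C(=C)C1=C(C)C
F4 | step 16 | 5-(chloromethyl)hexa-1,5-dien-3-one | C=CC(=O)CC(=C)CCl
F5 | step 16 | (2E)-4-[(3R,5R)-5-[3-(chloromethyl)but-3-enoyl]-4,4-dimethyl-1-oxo-1,3,4,5,6,7-hexahydro-2-benzofuran-3-yl]-3-methylbut-2-enal | O=C/C=C(C)/C[C@H]1OC(=O)C2=C1C(C)(C)[C@H](C(=O)CC(=C)CCl)CC2
F6 | step 16 | (1R,6S,7E,10R)-6-hydroxy-2-oxoverticilla-4(20),7,11-trien-18,10-olide | C=C1CC(=O)[C@@H]2CCC3=C([C@@H](C/C(C)=C/[C@@H](O)C1)OC3=O)C2(C)C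
F7 | step 14 | (7S,8E,11R)-3,11-dihydroxy-9,13-dimethyl-5-methylidene-12-[(trimethylsilyl)ethynyl]tetradeca-1,8,12-trien-7-yl acetate | C=CC(O)CC(=C)C[C@H](OC(C)=O)/C=C(C)/C[C@@H](O)C(C#C[Si](C)(C)C)=C(C)C
F8 | step 14 | (7S,8E,11R)-12-ethynyl-3,11-dihydroxy-9,13-dimethyl-5-methylidenetetradeca-1,8,12-trien-7-yl acetate | C=CC(O)CC(=C)C[C@H](OC(C)=O)/C=C(C)/C[C@@H](O)C(C#C)=C(C)C
F9 | step 3 | (4R)-5-iodo-6-methylhept-5-en-1-yn-4-ol | C#CC[C@@H](O)C(I)=C(C)C
F10 | step 3 | triethyl{[(4R)-5-iodo-6-methylhept-5-en-1-yn-4-yl]oxy}silane | C#CC[C@@H](O[Si](CC)(CC)CC)C(I)=C(C)C
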